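**Retrosynthetic overview**

- Target ⇐ global O-demethylation/tert-butyl ester cleavage of a protected isochromanone. Its lactone ring is closed last: the C3 oxygen adds 6-exo-dig to a phenylethynyl group on C8a whose inner carbon is C1, and ozonolysis of the resulting enol ether leaves C1=O.
- Key disconnection (C8a–C1 and C4a–C4): 3,4,5-trimethoxybenzyne, lithium phenylacetylide (C1 synthon) and an (S)-5-silyloxy-5,6-dihydropyran-2-one (C4 acceptor that already carries C3) are joined in one flask through an ortho-alkynyl aryl cuprate.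
- Enabling feature: on the benzene ring the aryne bond C4a≡C8a lies between C5 (OMe) and C8 (H). The C5 oxygen polarises the aryne so that the nucleophile (C1) enters at C8a and the metal ends at C4a, from where the ring is delivered to C4 anti to the C3 oxygen.
- C2′ is then set by trans alkylation of the δ-lactone enolate; the lactone CH2O carbon is oxidised to the C3 carboxyl.
- Ring order: δ-lactone (temporary ring, ring-closing metathesis) → opened → isochromanone ring (alkoxide/alkyne closure, then ozonolysis); the benzene ring is bought.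

Key step: step 4

Remark: locants C1–C8a are those of the isochroman-1-one ring, and C2′/C3′ are the CH and CH2 of the succinic acid arm. In these terms the target SMILES is read as 3S,4S,2′R. Stages run in one flask without isolation count as one step.

Step 1
Reactants: 1 (S)-but-3-ene-1,2-diol; 2 acryloyl chloride
Product: 3 (2S)-2-hydroxybut-3-en-1-yl prop-2-enoate
Conditions: 2 (1.0 equiv), 2,4,6-collidine, CH2Cl2, −78 °C
Reagents that add atoms: none
Why: Acyl transfer to the less hindered primary hydroxyl of the 1,2-diol (selective mono-esterification at low temperature) should install the acrylate without touching the allylic stereocenter.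

Step 2
Reactants: 3 (2S)-2-hydroxybut-3-en-1-yl prop-2-enoate
Product: 4 (2S)-2-[(tert-butyldiphenylsilyl)oxy]but-3-en-1-yl prop-2-enoate
Conditions: t-BuPh2SiCl, Et3N, DMAP (10 mol%), CH2Cl2, rt
Reagents that add atoms: tert-butyl(chloro)diphenylsilane, CC(C)(C)[Si](Cl)(c1ccccc1)c1ccccc1
Why: Silyl ether formation on the remaining secondary alcohol gives a bulky, migration-resistant protecting group that later steers the conjugate addition and survives LiOH; the stereocenter is not involved.

Step 3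
Reactants: 4 (2S)-2-[(tert-butyldiphenylsilyl)oxy]but-3-en-1-yl prop-2-enoate
Product: 5 (5S)-5-[(tert-butyldiphenylsilyl)oxy]-5,6-dihydro-2H-pyran-2-one
Conditions: second-generation Grubbs catalyst (5 mol%), toluene, 80 °C, 0.01 M
Reagents that add atoms: none
Why: Ring-closing metathesis between the acrylate and the vinyl group should close the six-membered α,β-unsaturated lactone (a temporary ring that fixes the Z-enoate and ties the C2′ carboxyl to the future C3 carboxyl carbon) with loss of ethene and no change at the stereocenter.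

Step 4
Reactants: 6 5-bromo-1,2,3-trimethoxybenzene; 7 phenylacetylene; 5 (5S)-5-[(tert-butyldiphenylsilyl)oxy]-5,6-dihydro-2H-pyran-2-one
Product: 12 (4S,5S)-5-[(tert-butyldiphenylsilyl)oxy]-4-[2,3,4-trimethoxy-6-(phenylethynyl)phenyl]oxan-2-one, via 3,4,5-trimethoxybenzyne 8 (not isolated), via ortho-alkynyl aryllithium 9 (not isolated), via lithium aryl(alkynyl)cuprate 10 (not isolated), via silyl ketene acetal 11 (not isolated)
Conditions: 7 (3.2 equiv), lithium 2,2,6,6-tetramethylpiperidide (4.8 equiv), 6 (1.5 equiv), THF–pentane, −78 °C to rt; CuBr·SMe2 (1.5 equiv), −78 °C; Me3SiCl (3 equiv), 5 (1.0 equiv), −78 to −30 °C; 1 M HCl work-up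
Reagents that add atoms: none
Why: Lithium 2,2,6,6-tetramethylpiperidide deprotonates 7 and then 6 at the C–H flanked by bromine and the C5 methoxy group, loss of LiBr gives aryne 8, and lithium phenylacetylide adds to its C8a terminus, the carbon remote from the C5 oxygen, because the charge then develops at C4a beside that inductively withdrawing, lithium-binding oxygen (bond C8a–C1, aryllithium 9). With CuBr·SMe2 and the second acetylide equivalent, 9 becomes the mixed cuprate 10, whose alkynyl ligand does not transfer, so that only the aryl group is delivered to the β-carbon C4 of 5 under Me3SiCl activation (bond C4a–C4), giving ketene acetal 11 and, on work-up, 12. The closest known reaction types are the base-mediated alkynylation of haloarenes through arynes with interception of the ortho-lithiated product, and the conjugate addition of mixed aryl cuprates to 5-oxygenated 5,6-dihydropyran-2-ones. No ring is closed in this step (the isochromanone ring follows in step 7). The new stereocenter C4 is controlled by the existing C3 stereocenter of 5, the aryl group entering anti to the bulky silyloxy group (4,5-trans, 4S). The step needs regioselective opening of the aryne (secured by the C5 methoxy group next to C4a), aryl instead of alkynyl transfer (secured by the strong copper–alkynyl bond) and 1,4- instead of 1,2-addition (secured by the soft cuprate and Me3SiCl).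

Step 5
Reactants: 12 (4S,5S)-5-[(tert-butyldiphenylsilyl)oxy]-4-[2,3,4-trimethoxy-6-(phenylethynyl)phenyl]oxan-2-one; 13 tert-butyl bromoacetate
Product: 15 tert-butyl 2-{(3R,4S,5S)-5-[(tert-butyldiphenylsilyl)oxy]-2-oxo-4-[2,3,4-trimethoxy-6-(phenylethynyl)phenyl]oxan-3-yl}acetate, via lithium enolate 14 (not isolated)
Conditions: LiN(SiMe3)2 (1.1 equiv), THF, −78 °C; 13 (1.5 equiv), DMPU, −78 to −40 °C
Reagents that add atoms: none
Why: Alkylation of the δ-lactone lithium enolate 14 with the reactive α-bromo ester should occur on the face opposite to the neighbouring C4 aryl group (1,2-trans induction known for β-substituted lactone enolates), which sets C2′.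

Step 6
Reactants: 15 tert-butyl 2-{(3R,4S,5S)-5-[(tert-butyldiphenylsilyl)oxy]-2-oxo-4-[2,3,4-trimethoxy-6-(phenylethynyl)phenyl]oxan-3-yl}acetate
Product: 18 (2R,3S,4S)-2-[2-(tert-butoxy)-2-oxoethyl]-4-[(tert-butyldiphenylsilyl)oxy]-3-[2,3,4-trimethoxy-6-(phenylethynyl)phenyl]pentanedioic acid, via lithium hydroxy carboxylate 16 (not isolated), via aldehyde 17 (not isolated)
Conditions: LiOH (1.5 equiv), THF–H2O, 0 °C; then TEMPO (20 mol%), PhI(OAc)2 (2.5 equiv), MeCN–H2O, rt
Reagents that add atoms: lithium hydroxide, [Li+].[OH-]; water, O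
Why: Saponification opens the δ-lactone by acyl–oxygen cleavage to 16 and the freed primary alcohol is oxidised through aldehyde 17 to the acid by the TEMPO/PhI(OAc)2 (oxoammonium) oxidation, conditions that should spare the hindered silyl ether, the alkyne and the tert-butyl ester and under which C2′ is protected from epimerisation as its carboxylate.

Step 7
Reactants: 18 (2R,3S,4S)-2-[2-(tert-butoxy)-2-oxoethyl]-4-[(tert-butyldiphenylsilyl)oxy]-3-[2,3,4-trimethoxy-6-(phenylethynyl)phenyl]pentanedioic acid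
Product: 21 (2R)-4-(tert-butoxy)-2-[(3S,4S)-3-carboxy-5,6,7-trimethoxy-1-oxo-3,4-dihydro-1H-isochromen-4-yl]-4-oxobutanoic acid, via hydroxy diacid 19 (not isolated), via benzylidene isochroman 20 (not isolated)
Conditions: Bu4NF (5 equiv), THF, 60 °C; then O3, CH2Cl2–MeOH, −78 °C; Me2S; 1 M HCl
Reagents that add atoms: ozone, [O-][O+]=O
Why: Fluoride removes the silyl group and the C3 alkoxide of 19 should add anti across the diaryl alkyne in the 6-exo-dig mode at C1 (base-mediated hydroalkoxylation of an ortho-alkynylaryl alcohol, closing the isochroman ring with retention at C3) to give 20, whose electron-rich enol ether double bond is then cleaved by ozone (ozonolysis) to leave the lactone carbonyl at C1.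

Step 8
Reactants: 21 (2R)-4-(tert-butoxy)-2-[(3S,4S)-3-carboxy-5,6,7-trimethoxy-1-oxo-3,4-dihydro-1H-isochromen-4-yl]-4-oxobutanoic acid
Product: 22 (2R)-2-[(3S,4S)-3-carboxy-5,6,7-trihydroxy-1-oxo-3,4-dihydro-1H-isochromen-4-yl]butanedioic acid
Conditions: BBr3 (12 equiv), CH2Cl2, −78 °C to rt; then H2O, 0 °C; reverse-phase chromatography
Reagents that add atoms: none
Why: BBr3 should cleave the three aryl methyl ethers and the tert-butyl ester (Lewis acid-assisted ether and ester dealkylation, as is usual for methoxylated dihydroisocoumarins) without touching the lactone or any stereocenter.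

**Compound list**

1 | (S)-but-3-ene-1,2-diol | C=C[C@H](O)CO | starting material
2 | acryloyl chloride | C=CC(=O)Cl | starting material
3 | (2S)-2-hydroxybut-3-en-1-yl prop-2-enoate | C=C[C@H](O)COC(=O)C=C | intermediate
4 | (2S)-2-[(tert-butyldiphenylsilyl)oxy]but-3-en-1-yl prop-2-enoate | C=C[C@H](O[Si](c1ccccc1)(c1ccccc1)C(C)(C)C)COC(=O)C=C | intermediate
5 | (5S)-5-[(tert-butyldiphenylsilyl)oxy]-5,6-dihydro-2H-pyran-2-one | O=C1C=C[C@H](O[Si](c2ccccc2)(c2ccccc2)C(C)(C)C)CO1 | intermediate
6 | 5-bromo-1,2,3-trimethoxybenzene | COc1cc(Br)cc(OC)c1OC | starting material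
7 | phenylacetylene | C#Cc1ccccc1 | starting material
8 | 3,4,5-trimethoxybenzyne (1,2-didehydro-3,4,5-trimethoxybenzene) | COC1=C(OC)C(OC)=CC#C1 | intermediate
9 | [2,3,4-trimethoxy-6-(phenylethynyl)phenyl]lithium | [Li]c1c(OC)c(OC)c(OC)cc1C#Cc1ccccc1 | intermediate
10 | lithium (phenylethynyl)[2,3,4-trimethoxy-6-(phenylethynyl)phenyl]cuprate | [Li+].COc1cc(C#Cc2ccccc2)c([Cu-]C#Cc2ccccc2)c(OC)c1OC | intermediate
11 | trimethylsilyl ketene acetal of 12 (6-trimethylsilyloxy-3,4-dihydro-2H-pyran, ring stereocenters as in 12) | C[Si](C)(C)OC1=C[C@@H](c2c(OC)c(OC)c(OC)cc2C#Cc2ccccc2)[C@H](O[Si](c2ccccc2)(c2ccccc2)C(C)(C)C)CO1 | intermediate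
12 | (4S,5S)-5-[(tert-butyldiphenylsilyl)oxy]-4-[2,3,4-trimethoxy-6-(phenylethynyl)phenyl]oxan-2-one | O=C1C[C@@H](c2c(OC)c(OC)c(OC)cc2C#Cc2ccccc2)[C@H](O[Si](c2ccccc2)(c2ccccc2)C(C)(C)C)CO1 | intermediate
13 | tert-butyl bromoacetate | CC(C)(C)OC(=O)CBr | starting material
14 | lithium enolate of 12 | [Li+].[O-]C1=C[C@@H](c2c(OC)c(OC)c(OC)cc2C#Cc2ccccc2)[C@H](O[Si](c2ccccc2)(c2ccccc2)C(C)(C)C)CO1 | intermediate
15 | tert-butyl 2-{(3R,4S,5S)-5-[(tert-butyldiphenylsilyl)oxy]-2-oxo-4-[2,3,4-trimethoxy-6-(phenylethynyl)phenyl]oxan-3-yl}acetate | O=C1[C@H](CC(=O)OC(C)(C)C)[C@@H](c2c(OC)c(OC)c(OC)cc2C#Cc2ccccc2)[C@H](O[Si](c2ccccc2)(c2ccccc2)C(C)(C)C)CO1 | intermediate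
16 | lithium (2R,3S,4S)-2-[2-(tert-butoxy)-2-oxoethyl]-4-[(tert-butyldiphenylsilyl)oxy]-5-hydroxy-3-[2,3,4-trimethoxy-6-(phenylethynyl)phenyl]pentanoate | [Li+].CC(C)(C)OC(=O)C[C@@H](C(=O)[O-])[C@@H](c1c(OC)c(OC)c(OC)cc1C#Cc1ccccc1)[C@H](O[Si](c1ccccc1)(c1ccccc1)C(C)(C)C)CO | intermediate
17 | (2R,3S,4S)-2-[2-(tert-butoxy)-2-oxoethyl]-4-[(tert-butyldiphenylsilyl)oxy]-5-oxo-3-[2,3,4-trimethoxy-6-(phenylethynyl)phenyl]pentanoic acid | CC(C)(C)OC(=O)C[C@@H](C(=O)O)[C@@H](c1c(OC)c(OC)c(OC)cc1C#Cc1ccccc1)[C@H](O[Si](c1ccccc1)(c1ccccc1)C(C)(C)C)C=O | intermediate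
18 | (2R,3S,4S)-2-[2-(tert-butoxy)-2-oxoethyl]-4-[(tert-butyldiphenylsilyl)oxy]-3-[2,3,4-trimethoxy-6-(phenylethynyl)phenyl]pentanedioic acid | CC(C)(C)OC(=O)C[C@@H](C(=O)O)[C@@H](c1c(OC)c(OC)c(OC)cc1C#Cc1ccccc1)[C@H](O[Si](c1ccccc1)(c1ccccc1)C(C)(C)C)C(=O)O | intermediate
19 | (2R,3S,4S)-2-[2-(tert-butoxy)-2-oxoethyl]-4-hydroxy-3-[2,3,4-trimethoxy-6-(phenylethynyl)phenyl]pentanedioic acid (present as its tetrabutylammonium salt) | CC(C)(C)OC(=O)C[C@@H](C(=O)O)[C@@H](c1c(OC)c(OC)c(OC)cc1C#Cc1ccccc1)[C@H](O)C(=O)O | intermediate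
20 | (2R)-2-[(1Z,3S,4S)-1-benzylidene-3-carboxy-5,6,7-trimethoxy-3,4-dihydro-1H-isochromen-4-yl]-4-(tert-butoxy)-4-oxobutanoic acid (present as its tetrabutylammonium salt) | CC(C)(C)OC(=O)C[C@@H](C(=O)O)[C@H]1c2c(OC)c(OC)c(OC)cc2/C(=C/c2ccccc2)O[C@@H]1C(=O)O | intermediate
21 | (2R)-4-(tert-butoxy)-2-[(3S,4S)-3-carboxy-5,6,7-trimethoxy-1-oxo-3,4-dihydro-1H-isochromen-4-yl]-4-oxobutanoic acid | CC(C)(C)OC(=O)C[C@@H](C(=O)O)[C@H]1c2c(OC)c(OC)c(OC)cc2C(=O)O[C@@H]1C(=O)O | intermediate
22 | (2R)-2-[(3S,4S)-3-carboxy-5,6,7-trihydroxy-1-oxo-3,4-dihydro-1H-isochromen-4-yl]butanedioic acid | O=C(O)C[C@@H](C(=O)O)[C@H]1c2c(cc(O)c(O)c2O)C(=O)O[C@@H]1C(=O)O | target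

Total step count: 8. Longest linear sequence: 8 steps (1 → 3 → 4 → 5 → 12 → 15 → 18 → 21 → 22); 2, 6, 7 and 13 are bought.

**Steps most likely to fail**

Step 4. The ortho-lithiated intermediate may be protonated by the amine that the base leaves behind, or the doubly ortho-substituted aryl group may be transferred from copper too slowly, so that the lactone is lost to base-induced decomposition and facial selectivity erodes. In the fallback the two bonds are made one after the other by known reactions. Compound 6 is iodinated next to bromine (N-iodosuccinimide, CF3CO2H, MeCN) to 1-bromo-2-iodo-3,4,5-trimethoxybenzene F1. Iodine–magnesium exchange (i-PrMgCl·LiCl, THF, −40 °C) gives the aryl Grignard reagent F2. Its copper-catalysed conjugate addition to 5 (CuBr·SMe2, Me3SiCl, −78 °C, aqueous work-up) gives the bromoaryl lactone F3. Copper-free Sonogashira coupling of F3 with 7 (Pd(OAc)2, XPhos, Cs2CO3, MeCN, 80 °C) returns to 12.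

Step 7. The alkoxide may fail to add to the diaryl alkyne or may close in the 7-endo mode, and ozone may attack the trimethoxybenzene ring. The fallback sets out from 18 and reaches C1 through an aldehyde instead. Semihydrogenation (H2, Pd/CaCO3 poisoned with Pb(OAc)2, quinoline) gives the Z-stilbene F4. Oxidative cleavage (OsO4 cat., NaIO4, 2,6-lutidine) gives the aryl aldehyde F5. Fluoride desilylation (Bu4NF, THF) lets the C3 hydroxyl close onto the aldehyde to the lactol F6. Oxidation of the lactol (TEMPO, PhI(OAc)2) returns to 21.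

Step 6. The silyl group may migrate from the C3 oxygen to the liberated primary alkoxide, or the hydroxy acid may relactonise before it is oxidised. In the fallback the δ-lactone is kept closed until the isochromanone exists. From 15, buffered desilylation (Bu4NF, AcOH, THF) gives the hydroxy lactone F7. Gold-catalysed 6-exo-dig hydroalkoxylation (Ph3PAuNTf2, CH2Cl2; neutral, to avoid δ-to-γ translactonisation) gives the enol ether lactone F8. Ozonolysis (O3, then Me2S) gives the bis-lactone F9. Saponification of the more electrophilic aliphatic δ-lactone (LiOH, 1 equiv, 0 °C) gives the hydroxy carboxylate F10, and TEMPO/PhI(OAc)2 oxidation of its primary alcohol returns to 21.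

**Further compounds**

F1 | step 4 | 1-bromo-2-iodo-3,4,5-trimethoxybenzene | COc1cc(Br)c(I)c(OC)c1OC
F2 | step 4 | (6-bromo-2,3,4-trimethoxyphenyl)magnesium chloride | COc1cc(Br)c([Mg]Cl)c(OC)c1OC
F3 | step 4 | (4S,5S)-4-(6-bromo-2,3,4-trimethoxyphenyl)-5-[(tert-butyldiphenylsilyl)oxy]oxan-2-one | O=C1C[C@@H](c2c(OC)c(OC)c(OC)cc2Br)[C@H](O[Si](c2ccccc2)(c2ccccc2)C(C)(C)C)CO1
F4 | step 7 | (2R,3S,4S)-2-[2-(tert-butoxy)-2-oxoethyl]-4-[(tert-butyldiphenylsilyl)oxy]-3-{2,3,4-trimethoxy-6-[(Z)-2-phenylethenyl]phenyl}pentanedioic acid | CC(C)(C)OC(=O)C[C@@H](C(=O)O)[C@@H](c1c(OC)c(OC)c(OC)cc1/C=C\c1ccccc1)[C@H](O[Si](c1ccccc1)(c1ccccc1)C(C)(C)C)C(=O)O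
F5 | step 7 | (2R,3S,4S)-2-[2-(tert-butoxy)-2-oxoethyl]-4-[(tert-butyldiphenylsilyl)oxy]-3-(6-formyl-2,3,4-trimethoxyphenyl)pentanedioic acid | CC(C)(C)OC(=O)C[C@@H](C(=O)O)[C@@H](c1c(OC)c(OC)c(OC)cc1C=O)[C@H](O[Si](c1ccccc1)(c1ccccc1)C(C)(C)C)C(=O)O
F6 | step 7 | (2R)-4-(tert-butoxy)-2-[(3S,4S)-3-carboxy-1-hydroxy-5,6,7-trimethoxy-3,4-dihydro-1H-isochromen-4-yl]-4-oxobutanoic acid (lactol, both C1 epimers) | CC(C)(C)OC(=O)C[C@@H](C(=O)O)[C@H]1c2c(OC)c(OC)c(OC)cc2C(O)O[C@@H]1C(=O)O
F7 | step 6 | tert-butyl 2-{(3R,4S,5S)-5-hydroxy-2-oxo-4-[2,3,4-trimethoxy-6-(phenylethynyl)phenyl]oxan-3-yl}acetate | O=C1[C@H](CC(=O)OC(C)(C)C)[C@@H](c2c(OC)c(OC)c(OC)cc2C#Cc2ccccc2)[C@H](O)CO1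
F8 | step 6 | enol ether lactone: 15 after loss of the silyl group and closure of the C3 oxygen onto C1 as a (Z)-1-benzylidene isochroman, δ-lactone intact | O=C1[C@H](CC(=O)OC(C)(C)C)[C@H]2c3c(OC)c(OC)c(OC)cc3/C(=C/c3ccccc3)O[C@@H]2CO1
F9 | step 6 | bis-lactone: the isochroman-1-one corresponding to F8, δ-lactone intact | O=C1[C@H](CC(=O)OC(C)(C)C)[C@H]2c3c(OC)c(OC)c(OC)cc3C(=O)O[C@@H]2CO1
F10 | step 6 | lithium (2R)-4-(tert-butoxy)-2-[(3S,4S)-3-(hydroxymethyl)-5,6,7-trimethoxy-1-oxo-3,4-dihydro-1H-isochromen-4-yl]-4-oxobutanoate | [Li+].CC(C)(C)OC(=O)C[C@@H](C(=O)[O-])[C@H]1c2c(OC)c(OC)c(OC)cc2C(=O)O[C@@H]1CO
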